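**Plan**
- Retrosynthesis: the C6 carbinol comes from a C6 ketone; the seven-membered ring is cut at C8–C9 (allylsilane onto enone) and at C6–C7 (aldehyde plus alkenyl triflate), which splits the C20 skeleton into two C10 halves.
- The cyclopentene half is cut at C4–C5. The unit C1–C5 with the methyl on alkene carbon C4, the carbonyl-level carbon C6 on C5 and a 2-propenyl-type branch (C10, C9, exocyclic CH2) on C1 is the ring-contracted form of (R)-carvone, so this bond is made by Wolff ring contraction of a 6-diazocarvone (temporary six-membered ring C1–C2–C3–C4–C6–C5).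
- The other half (C7, C8, C11–C15 and the oxolane) is trans-furanoid linalool oxide from (R)-linalool; its vinyl group becomes C7 and C8.
- Forward order: oxolane first, cyclopentene by ring contraction, union of the halves at C6–C7, seven-membered ring last at C8–C9, then reduction at C6.
- Stereochemistry: C11 from linalool, C14 from Shi epoxidation and 5-exo opening, C1 from carvone, C5 by kinetic protonation after the ring contraction, C7 by protonation of the cyclisation enolate and C6 by hydride addition, both on the convex face of the cis-fused bicycle.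

Key step: step 8

Remark: atom numbers are those of the dictyol skeleton: C1 and C5 ring fusion, C2–C4 cyclopentene (methyl on C4), C6 carbinol carbon, C7 the ring carbon bearing the oxolane, C8 and C9 ring methylenes, C10 the ring carbon of the exocyclic methylidene, C11 and C14 the oxolane carbons next to oxygen, C15 the acetoxy-bearing carbon.

**Step 1**
Reactants: 1 (R)-linalool
Product: 3 trans-furanoid linalool oxide, via epoxylinalool 2 (not isolated)
Conditions: 1,2:4,5-di-O-isopropylidene-β-L-erythro-2,3-hexodiulo-2,6-pyranose (Shi ketone of the L series, 30 mol %), KHSO5 (as Oxone), K2CO3, Bu4NHSO4 (cat.), aqueous Na2B4O7 buffer, MeCN/CH2(OMe)2, 0 °C; extractive work-up; then camphorsulfonic acid (cat.), CH2Cl2, 0 °C to rt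
Reagents that add atoms: potassium peroxymonosulfate, [K+].[O-]S(=O)(=O)OO
Why: Shi asymmetric epoxidation attacks only the electron-rich trisubstituted alkene, with the catalyst enantiomer chosen to give the (6S)-epoxide, and acid then promotes 5-exo opening by the tertiary hydroxyl with inversion at the epoxide CH carbon, so C14 is set by the catalyst, C11 comes unchanged from (R)-linalool and the 2,5-trans oxolane should result (the pyran isomer from 6-endo opening is the expected minor by-product).

**Step 2**
Reactants: 3 trans-furanoid linalool oxide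
Product: 4 linalool oxide acetate
Conditions: Ac2O, Et3N, 4-(dimethylamino)pyridine (cat.), CH2Cl2, 40 °C
Reagents that add atoms: acetic anhydride, CC(=O)OC(C)=O
Why: 4-(Dimethylamino)pyridine-catalysed acylation of the only hydroxyl installs the tertiary acetate of the target early, since every later step on this half is neutral, Lewis acidic or a mild hydride reduction that a hindered tertiary ester should survive; no stereocenter is touched.

**Step 3**
Reactants: 4 linalool oxide acetate
Product: 5 oxolanyl methyl ketone
Conditions: PdCl2(quinox) (5 mol %; quinox = 2-(4,5-dihydro-1,3-oxazol-2-yl)quinoline), AgSbF6 (cat.), t-BuOOH (70% aq.), CH2Cl2, rt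
Reagents that add atoms: tert-butyl hydroperoxide, CC(C)(C)OO
Why: Peroxide-mediated Tsuji–Wacker oxidation, which is Markovnikov-selective for protected allylic alcohols, turns the vinyl group into the methyl ketone (its two carbons become C7 and C8) without affecting the adjacent quaternary stereocenter.

**Step 4**
Reactants: 5 oxolanyl methyl ketone
Product: 7 alkenyl triflate, via potassium enolate 6 (not isolated)
Conditions: KN(SiMe3)2, THF, −78 °C; then PhN(SO2CF3)2, −78 °C to 0 °C
Reagents that add atoms: N-phenylbis(trifluoromethanesulfonimide), O=S(=O)(N(c1ccccc1)S(=O)(=O)C(F)(F)F)C(F)(F)F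
Why: The ketone can enolise only towards its methyl group, so enol triflate formation by O-sulfonylation of the potassium enolate should give the 1,1-disubstituted alkenyl triflate as a single regioisomer, the less acidic acetate remaining intact at −78 °C.

**Step 5**
Reactants: 8 (R)-carvone
Product: 9 10-chlorocarvone
Conditions: Ca(OCl)2, solid CO2, CH2Cl2/H2O, 0 °C
Reagents that add atoms: calcium hypochlorite, [Ca+2].[O-]Cl.[O-]Cl
Why: Ene-type allylic chlorination by hypochlorous acid takes place at the electron-rich 1,1-disubstituted alkene and leaves the electron-poor enone alone; the stereocenter is not involved.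

**Step 6**
Reactants: 9 10-chlorocarvone
Product: 10 carvone allylsilane
Conditions: Me3SiSiMe3, Pd(PPh3)4 (5 mol %), toluene, 110 °C, sealed tube
Reagents that add atoms: hexamethyldisilane, C[Si](C)(C)[Si](C)(C)C
Why: Palladium-catalysed silylation of the allylic chloride with the disilane runs through a symmetrical 2-substituted π-allyl palladium intermediate that has no hydrogen available for diene formation, so both termini give the same allylsilane and the enone is inert to the disilane.

**Step 7**
Reactants: 10 carvone allylsilane
Product: 13 diazo ketone, via lithium dienolate 11 (not isolated), via trifluoroacetyl ketone 12 (not isolated)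
Conditions: LiN(SiMe3)2, THF, −78 °C; CF3CO2CH2CF3, −78 °C; then CH3SO2N3, Et3N, H2O (1 equiv), MeCN, rt
Reagents that add atoms: methanesulfonyl azide, CS(=O)(=O)N=[N+]=[N-]
Why: Kinetic deprotonation of the enone at its α'-carbon, trifluoroacetylation of that position and diazo transfer from the sulfonyl azide with loss of the trifluoroacetyl group (detrifluoroacetylative Regitz-type diazo transfer) form the α'-diazo enone under conditions suited to base-sensitive enones; the adjacent stereocenter keeps its configuration.

**Step 8**
Reactants: 13 diazo ketone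
Product: 15 cis cyclopentene ester, via vinylketene 14 (not isolated)
Conditions: hν (medium-pressure Hg lamp, Pyrex filter, λ > 300 nm), degassed MeOH, 0 °C
Reagents that add atoms: methanol, CO
Why: Irradiation expels N2 from the ring-locked s-cis diazo ketone and, in the Wolff rearrangement, the alkenyl carbon C4 migrates from the carbonyl carbon C6 to the diazo carbon C5, which forms the C4–C5 bond, contracts the six-membered carvone ring to the cyclopentene and pushes C6 out of the ring as the ketene carbon of 14, to which methanol then adds. The closest known reaction type is the photochemical Wolff ring contraction of cyclic α'-diazo α,β-unsaturated ketones to cyclopentenyl vinylketenes and their capture as esters. The five-membered ring closes by a 1,2-shift inside the temporary six-membered ring (ring contraction), so rules for chain cyclisations do not apply. C5 is created when the ketene-derived dienol ketonises by protonation at the α-carbon on the face away from the bulky 2-(trimethylsilylmethyl)allyl group on C1, which should give the cis ester; C1, the position of the C3=C4 double bond and the C4 methyl are carried over from (R)-carvone. The step needs Wolff shift rather than carbene 1,2-hydrogen shift or insertion, which direct photolysis of a cyclic diazo ketone in a nucleophilic solvent favours, and α- rather than γ-protonation of the dienol, which is the kinetic course.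

**Step 9**
Reactants: 15 cis cyclopentene ester
Product: 17 cyclopentene aldehyde, via aluminium hemiacetal 16 (not isolated)
Conditions: i-Bu2AlH (1.05 equiv), CH2Cl2, −78 °C; MeOH, then aqueous KNaC4H4O6, −78 °C to rt
Reagents that add atoms: none
Why: Partial ester reduction with one equivalent of diisobutylaluminium hydride stops at the tetrahedral aluminium hemiacetal at −78 °C, which gives the aldehyde on neutral work-up without exposing the epimerisable β,γ-unsaturated α-carbon C5 to base.

**Step 10**
Reactants: 7 alkenyl triflate; 17 cyclopentene aldehyde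
Product: 19 allylic alcohol (both C6 epimers), via alkenylchromium 18 (not isolated)
Conditions: CrCl2 (4 equiv), NiCl2 (1 mol %), DMF, rt
Reagents that add atoms: none
Why: Nozaki–Hiyama–Kishi coupling forms the alkenylchromium from the hindered alkenyl triflate under nickel catalysis and adds it chemoselectively to the aldehyde under nearly neutral conditions, joining the two C10 halves at C6–C7 while tolerating the acetate, the allylsilane and the α-stereocenter; the configuration of the new carbinol carbon is irrelevant because it is oxidised next.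

**Step 11**
Reactants: 19 allylic alcohol
Product: 20 cross-conjugated enone
Conditions: Dess–Martin periodinane, NaHCO3, CH2Cl2, 0 °C
Reagents that add atoms: none
Why: Buffered Dess–Martin oxidation of the allylic alcohol gives the α-substituted vinyl ketone without acid or base that could move the ring double bond into conjugation or epimerise C5.

**Step 12**
Reactants: 20 cross-conjugated enone
Product: 22 hydroazulenone, via aluminium enolate 21 (not isolated)
Conditions: EtAlCl2 (2.5 equiv), CH2Cl2, −78 °C to −40 °C; aqueous KH2PO4/Na2HPO4 buffer (pH 7) at −78 °C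
Reagents that add atoms: none
Why: In this intramolecular Hosomi–Sakurai reaction the enone, held s-trans by aluminium chelation between the carbonyl and oxolane oxygens, is attacked at C8 by the alkene terminus of the allylsilane, loss of the silyl group places the exocyclic methylidene on C10 regiospecifically and closes the cis-fused seven-membered ring, and the aluminium enolate is protonated on work-up at C7 from the convex face (the face of H1 and H5), which should place the oxolane cis to C4.

**Step 13**
Reactants: 22 hydroazulenone
Product: 23 target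
Conditions: NaBH4, CeCl3·7H2O, MeOH, −40 °C to 0 °C
Reagents that add atoms: none
Why: Luche-type borohydride reduction should deliver hydride to the hindered ketone from the convex face, anti to the C4 and C11 substituents that flank the carbonyl on the other face, giving the 6S alcohol, while the tertiary acetate and the alkenes are not reduced.

**Compound list**
1 | (R)-linalool, (3R)-3,7-dimethylocta-1,6-dien-3-ol | C=C[C@](C)(O)CCC=C(C)C | starting material
2 | (3R)-5-[(2S)-3,3-dimethyloxiran-2-yl]-3-methylpent-1-en-3-ol (epoxylinalool, formed in situ) | C=C[C@](C)(O)CC[C@@H]1OC1(C)C | intermediate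
3 | 2-[(2R,5R)-5-ethenyl-5-methyloxolan-2-yl]propan-2-ol (trans-furanoid linalool oxide) | C=C[C@@]1(C)CC[C@H](C(C)(C)O)O1 | intermediate
4 | 2-[(2R,5R)-5-ethenyl-5-methyloxolan-2-yl]propan-2-yl acetate | C=C[C@@]1(C)CC[C@H](C(C)(C)OC(C)=O)O1 | intermediate
5 | 2-[(2R,5R)-5-acetyl-5-methyloxolan-2-yl]propan-2-yl acetate | CC(=O)[C@@]1(C)CC[C@H](C(C)(C)OC(C)=O)O1 | intermediate
6 | potassium 1-[(2R,5R)-5-(2-acetoxypropan-2-yl)-2-methyloxolan-2-yl]ethen-1-olate (formed in situ) | [K+].[O-]C(=C)[C@@]1(C)CC[C@H](C(C)(C)OC(C)=O)O1 | intermediate
7 | 2-[(2R,5R)-5-methyl-5-{1-[(trifluoromethanesulfonyl)oxy]ethenyl}oxolan-2-yl]propan-2-yl acetate | C=C(OS(=O)(=O)C(F)(F)F)[C@@]1(C)CC[C@H](C(C)(C)OC(C)=O)O1 | intermediate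
8 | (R)-carvone, (5R)-2-methyl-5-(prop-1-en-2-yl)cyclohex-2-en-1-one | CC1=CC[C@@H](C(C)=C)CC1=O | starting material
9 | (5R)-5-(3-chloroprop-1-en-2-yl)-2-methylcyclohex-2-en-1-one | CC1=CC[C@@H](C(=C)CCl)CC1=O | intermediate
10 | (5R)-2-methyl-5-[3-(trimethylsilyl)prop-1-en-2-yl]cyclohex-2-en-1-one | CC1=CC[C@@H](C(=C)C[Si](C)(C)C)CC1=O | intermediate
11 | lithium cross-conjugated dienolate of 10, deprotonated at the ring CH2 next to the carbonyl (formed in situ; stereocenter as in 10) | [Li+].[O-]C1=C[C@H](C(=C)C[Si](C)(C)C)CC=C1C | intermediate
12 | (5R)-2-methyl-6-(trifluoroacetyl)-5-[3-(trimethylsilyl)prop-1-en-2-yl]cyclohex-2-en-1-one (formed in situ; C6 epimers and enol) | CC1=CC[C@@H](C(=C)C[Si](C)(C)C)C(C(=O)C(F)(F)F)C1=O | intermediate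
13 | (5S)-6-diazo-2-methyl-5-[3-(trimethylsilyl)prop-1-en-2-yl]cyclohex-2-en-1-one (same spatial arrangement as in 10; the descriptor changes by priority only) | CC1=CC[C@@H](C(=C)C[Si](C)(C)C)C(=[N+]=[N-])C1=O | intermediate
14 | {(5R)-2-methyl-5-[3-(trimethylsilyl)prop-1-en-2-yl]cyclopent-2-en-1-ylidene}methanone (vinylketene, formed in situ) | CC1=CC[C@@H](C(=C)C[Si](C)(C)C)C1=C=O | intermediate
15 | methyl (1R,5R)-2-methyl-5-[3-(trimethylsilyl)prop-1-en-2-yl]cyclopent-2-ene-1-carboxylate (cis) | COC(=O)[C@H]1C(C)=CC[C@H]1C(=C)C[Si](C)(C)C | intermediate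
16 | diisobutylaluminium hemiacetal of 15 (tetrahedral adduct, formed in situ) | COC(O[Al](CC(C)C)CC(C)C)[C@H]1C(C)=CC[C@H]1C(=C)C[Si](C)(C)C | intermediate
17 | (1R,5R)-2-methyl-5-[3-(trimethylsilyl)prop-1-en-2-yl]cyclopent-2-ene-1-carbaldehyde | O=C[C@H]1C(C)=CC[C@H]1C(=C)C[Si](C)(C)C | intermediate
18 | 2-[(2R,5R)-5-[1-(dichlorochromio)ethenyl]-5-methyloxolan-2-yl]propan-2-yl acetate (alkenyl derivative of trivalent chromium, formed in situ) | C=C([Cr](Cl)Cl)[C@@]1(C)CC[C@H](C(C)(C)OC(C)=O)O1 | intermediate
19 | 2-[(2R,5R)-5-{3-hydroxy-3-[(1R,5R)-2-methyl-5-[3-(trimethylsilyl)prop-1-en-2-yl]cyclopent-2-en-1-yl]prop-1-en-2-yl}-5-methyloxolan-2-yl]propan-2-yl acetate (both carbinol epimers) | C=C(C(O)[C@H]1C(C)=CC[C@H]1C(=C)C[Si](C)(C)C)[C@@]1(C)CC[C@H](C(C)(C)OC(C)=O)O1 | intermediate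
20 | 2-[(2R,5R)-5-methyl-5-{3-[(1R,5R)-2-methyl-5-[3-(trimethylsilyl)prop-1-en-2-yl]cyclopent-2-en-1-yl]-3-oxoprop-1-en-2-yl}oxolan-2-yl]propan-2-yl acetate | C=C(C(=O)[C@H]1C(C)=CC[C@H]1C(=C)C[Si](C)(C)C)[C@@]1(C)CC[C@H](C(C)(C)OC(C)=O)O1 | intermediate
21 | chloro(ethyl)aluminium enolate of 22 (C6=C7 enolate, formed in situ) | CC[Al](Cl)OC1=C([C@@]2(C)CC[C@H](C(C)(C)OC(C)=O)O2)CCC(=C)[C@@H]2CC=C(C)[C@H]12 | intermediate
22 | 2-[(2R,5R)-5-methyl-5-[(3aR,5S,8aR)-3-methyl-8-methylidene-4-oxo-1,3a,4,5,6,7,8,8a-octahydroazulen-5-yl]oxolan-2-yl]propan-2-yl acetate | C=C1CC[C@@H]([C@@]2(C)CC[C@H](C(C)(C)OC(C)=O)O2)C(=O)[C@H]2C(C)=CC[C@@H]12 | intermediate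
23 | 2-[(2R,5R)-5-[(3aR,4S,5R,8aR)-4-hydroxy-3-methyl-8-methylidene-1,3a,4,5,6,7,8,8a-octahydroazulen-5-yl]-5-methyloxolan-2-yl]propan-2-yl acetate | C=C1CC[C@@H]([C@@]2(C)CC[C@H](C(C)(C)OC(C)=O)O2)[C@@H](O)[C@H]2C(C)=CC[C@@H]12 | target

**Step count and risks**
Total steps: 13 (steps 1–4 from (R)-linalool, steps 5–9 from (R)-carvone, steps 10–13 after union). Longest linear sequence: 9 steps (steps 5–13 from (R)-carvone).

Most likely to fail, step 12: 1,2-addition of the allylsilane to the carbonyl (five-membered ring closure), protodesilylation or enolisation towards C5 may compete with conjugate ring closure, and protonation of the enolate at C7 may be poorly face-selective. The fallback uses the 1,2-mode on purpose and corrects it by a sigmatropic ring expansion. It sets out from 20, which with Bu4NF (THF, 4 Å molecular sieves, 0 °C) should give the cis-fused tertiary alcohol 2-[(2R,5R)-5-{1-[(3aR,6aR)-1-hydroxy-6-methyl-3-methylidene-1,2,3,3a,4,6a-hexahydropentalen-1-yl]ethenyl}-5-methyloxolan-2-yl]propan-2-yl acetate F1, a 3-hydroxy-1,5-diene. KN(SiMe3)2 and 18-crown-6 in THF (0 °C to rt) should then trigger an anionic oxy-Cope rearrangement that breaks the bond between C6 and the ring CH2, joins C8 to the exocyclic methylene carbon and expands the five-membered ring by two atoms to the potassium enolate of the hydroazulenone F2. Protonation with acetic acid at −78 °C returns to 22.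

Step 8: the ketonisation of the ketene-derived dienol may show low facial selectivity, or C5 may epimerise afterwards, so that the trans ester accumulates. The fallback sets C5 in a separate operation instead of in the photolysis. It sets out from the ester mixture obtained from 13, that is 15 together with methyl (1S,5R)-2-methyl-5-[3-(trimethylsilyl)prop-1-en-2-yl]cyclopent-2-ene-1-carboxylate F3. LiN(i-Pr)2 in THF at −78 °C converts both into the common lithium ester dienolate F4, which is protonated at the α-carbon at −78 °C with the bulky acid 2,6-di-tert-butyl-4-methylphenol on the face away from the C1 side chain; this returns to 15.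

Step 10: formation or addition of the hindered alkenylchromium may be slow, and aldehyde 17 may epimerise or isomerise to the conjugated aldehyde while it waits. The fallback is an acyl cross-coupling that avoids both the aldehyde and the oxidation. It sets out from 13 and 7: photolysis of 13 in THF containing ethanethiol should give, by way of ketene 14, S-ethyl (1R,5R)-2-methyl-5-[3-(trimethylsilyl)prop-1-en-2-yl]cyclopent-2-ene-1-carbothioate F5; 7 is converted with Me3SnSnMe3, Pd(PPh3)4 and LiCl (THF, 60 °C) into 2-[(2R,5R)-5-methyl-5-[1-(trimethylstannyl)ethenyl]oxolan-2-yl]propan-2-yl acetate F6. Base-free Liebeskind–Srogl coupling of the two (Pd2(dba)3, tri(2-furyl)phosphine, CuO2PPh2, THF, 50 °C) should give enone 20 directly, where the route is rejoined.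

Further compounds
F1 | step 12 | 2-[(2R,5R)-5-{1-[(3aR,6aR)-1-hydroxy-6-methyl-3-methylidene-1,2,3,3a,4,6a-hexahydropentalen-1-yl]ethenyl}-5-methyloxolan-2-yl]propan-2-yl acetate (carbinol configuration open) | C=C(C1(O)CC(=C)[C@@H]2CC=C(C)[C@H]12)[C@@]1(C)CC[C@H](C(C)(C)OC(C)=O)O1
F2 | step 12 | potassium enolate of 22 (C6=C7 enolate) | [K+].[O-]C1=C([C@@]2(C)CC[C@H](C(C)(C)OC(C)=O)O2)CCC(=C)[C@@H]2CC=C(C)[C@H]12
F3 | step 8 | methyl (1S,5R)-2-methyl-5-[3-(trimethylsilyl)prop-1-en-2-yl]cyclopent-2-ene-1-carboxylate (trans epimer of 15) | COC(=O)[C@@H]1C(C)=CC[C@H]1C(=C)C[Si](C)(C)C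
F4 | step 8 | lithium dienolate of 15 (ester enolate, C5 trigonal) | [Li+].[O-]C(OC)=C1C(C)=CC[C@H]1C(=C)C[Si](C)(C)C
F5 | step 10 | S-ethyl (1R,5R)-2-methyl-5-[3-(trimethylsilyl)prop-1-en-2-yl]cyclopent-2-ene-1-carbothioate | CCSC(=O)[C@H]1C(C)=CC[C@H]1C(=C)C[Si](C)(C)C
F6 | step 10 | 2-[(2R,5R)-5-methyl-5-[1-(trimethylstannyl)ethenyl]oxolan-2-yl]propan-2-yl acetate | C=C([Sn](C)(C)C)[C@@]1(C)CC[C@H](C(C)(C)OC(C)=O)O1
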